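Plan
1. Retrosynthesis (labdane numbering). The C19–O tiglate ester is cut first. Next come C12–C13 (B-alkyl Suzuki–Miyaura coupling with a (Z)-3-iodobut-2-enoate, which carries the 13Z geometry) and C11=C12 (Wittig). The C18 methyl then goes back to a second CH2OH arm, and the 7-ene goes back to a C7 ketone and its silyl enol ether.
2. Enabling feature. In ring B the bonds C5–C10 and C8–C9 lie opposite each other, so C5–C6–C7–C8 is a four-carbon diene unit and C9–C10 a two-carbon dienophile unit. Ring A is only C1–C4 bridging C10 to C5, so cutting these two bonds opens rings A and B at once and removes the adjacent stereocentres C5, C10 (quaternary) and C9.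
3. Forward direction. Geranyl acetate gives C1–C3, C9–C11, C20 and the (E)-C9=C10 alkene; triethyl methanetricarboxylate gives C4, C5, C18 and C19; a ketophosphonate gives C6–C8 and C17. The acyclic, achiral triene closes rings A and B together in one intramolecular Diels–Alder reaction, and the side chain is joined afterwards.
4. Stereochemistry. The relative configuration at C5, C8, C9 and C10 comes from the three alkene geometries and the endo transition state. The absolute configuration comes only from the (R,R)-tBu-box copper catalyst. C8 is erased later by the 7-ene.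
5. C4 becomes stereogenic only in the trans-decalin. There the open equatorial arm (C18) is tosylated and reduced to CH3, and the screened axial arm (C19) is kept for the tiglate. The acid travels as a 2-(trimethylsilyl)ethyl ester, so fluoride frees it beside the tiglate.

Key step: step 11

Assumption: the SMILES is read as the normal labdane series (5α-H, 9α-H, 10β-CH3), with the (E)-2-methylbut-2-enoate on the axial 4β-CH2O arm (C19) and a 13Z acid; labdane numbers and α/β labels are used for all intermediates, including the acyclic ones.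

Step 1
Reactants: 1 geranyl acetate
Product: 3 (E)-6-hydroxy-3-methylhex-2-en-1-yl acetate, via secondary ozonide 2 (not isolated)
Conditions: O3 (1 equiv), CH2Cl2, −78 °C; then NaBH4, MeOH, −78 → 0 °C
Reagents that add atoms: ozone, [O-][O+]=O
Why: Ozonolysis with reductive work-up: the electron-rich 6,7-alkene reacts much faster than the 2,3-alkene, which the allylic acetoxy group deactivates, and borohydride takes the ozonide directly to the primary alcohol (C3) with the (E)-alkene (later C9=C10) untouched.

Step 2
Reactants: 3 (E)-6-hydroxy-3-methylhex-2-en-1-yl acetate; 4 triethyl methanetricarboxylate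
Product: 5 triethyl (E)-7-acetoxy-5-methylhept-5-ene-1,1,1-tricarboxylate
Conditions: PPh3, DIAD, THF, 0 °C → rt
Reagents that add atoms: none
Why: Mitsunobu C-alkylation: the tricarboxylate C–H is acidic enough to act as the pronucleophile, so the activated primary alcohol is displaced directly and C3–C4 forms without a separate halide.

Step 3
Reactants: 5 triethyl (E)-7-acetoxy-5-methylhept-5-ene-1,1,1-tricarboxylate
Product: 6 (E)-2,2-bis(hydroxymethyl)-6-methyloct-6-ene-1,8-diol
Conditions: LiAlH4, THF, 0 °C → rt; H2O quench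
Reagents that add atoms: none
Why: Exhaustive LiAlH4 ester reduction, established for alkylated methanetricarboxylates, turns C4 into a tris(hydroxymethyl) carbon and also unmasks the C11 allylic alcohol, which is needed free in step 5.

Step 4
Reactants: 6 (E)-2,2-bis(hydroxymethyl)-6-methyloct-6-ene-1,8-diol
Product: 7 (E)-6-[5-(hydroxymethyl)-2,2-dimethyl-1,3-dioxan-5-yl]-3-methylhex-2-en-1-ol
Conditions: Me2C(OMe)2, PPTS (cat.), acetone, rt
Reagents that add atoms: 2,2-dimethoxypropane, COC(C)(C)OC
Why: Acid-catalysed transketalisation ties two of the three equivalent arms into the only cyclic ketal available, the 1,3-dioxane, and leaves the third arm (C5) and the remote allylic alcohol free, any open mixed ketal being lost on aqueous work-up.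

Step 5
Reactants: 7 (E)-6-[5-(hydroxymethyl)-2,2-dimethyl-1,3-dioxan-5-yl]-3-methylhex-2-en-1-ol
Product: 8 (E)-6-[5-(hydroxymethyl)-2,2-dimethyl-1,3-dioxan-5-yl]-3-methylhex-2-enal
Conditions: MnO2, CH2Cl2, rt
Reagents that add atoms: none
Why: Allylic oxidation with MnO2 touches only the allylic alcohol, so C11 and C5 are differentiated without a protecting group and the (E)-geometry is kept.

Step 6
Reactants: 8 (E)-6-[5-(hydroxymethyl)-2,2-dimethyl-1,3-dioxan-5-yl]-3-methylhex-2-enal
Product: 9 (E)-6-[5-(hydroxymethyl)-2,2-dimethyl-1,3-dioxan-5-yl]-3-methylhex-2-enoic acid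
Conditions: NaClO2, NaH2PO4, 2-methylbut-2-ene, tBuOH/H2O, 0 °C → rt
Reagents that add atoms: sodium chlorite, [Na+].[O-]Cl=O
Why: Pinnick oxidation converts the enal to the enoic acid without alkene isomerisation and leaves the primary alcohol and the ketal alone at the buffered pH.

Step 7
Reactants: 9 (E)-6-[5-(hydroxymethyl)-2,2-dimethyl-1,3-dioxan-5-yl]-3-methylhex-2-enoic acid
Product: 10 (E)-6-(5-formyl-2,2-dimethyl-1,3-dioxan-5-yl)-3-methylhex-2-enoic acid
Conditions: Dess–Martin periodinane, CH2Cl2, 0 °C → rt
Reagents that add atoms: none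
Why: Dess–Martin oxidation tolerates the free acid and gives the C5 aldehyde, which has no α-hydrogen and so can neither enolise nor eliminate.

Step 8
Reactants: 10 (E)-6-(5-formyl-2,2-dimethyl-1,3-dioxan-5-yl)-3-methylhex-2-enoic acid; 11 diethyl (2-oxobutyl)phosphonate
Product: 12 (E)-6-{2,2-dimethyl-5-[(E)-3-oxopent-1-en-1-yl]-1,3-dioxan-5-yl}-3-methylhex-2-enoic acid
Conditions: Ba(OH)2·8H2O, THF/H2O (40:1), rt; then aq. NaHSO4 to pH 4
Reagents that add atoms: none
Why: Horner–Wadsworth–Emmons olefination: the stabilised ketophosphonate anion adds reversibly to the hindered, non-enolisable aldehyde and collapses to the (E)-enone C5=C6, while the carboxylate is a spectator that is re-protonated on work-up.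

Step 9
Reactants: 12 (E)-6-{2,2-dimethyl-5-[(E)-3-oxopent-1-en-1-yl]-1,3-dioxan-5-yl}-3-methylhex-2-enoic acid; 13 2-oxazolidinone
Product: 15 3-[(E)-6-{2,2-dimethyl-5-[(E)-3-oxopent-1-en-1-yl]-1,3-dioxan-5-yl}-3-methylhex-2-enoyl]oxazolidin-2-one, via mixed pivalic anhydride 14 (not isolated)
Conditions: PivCl, Et3N, THF, −20 °C; then LiCl, 13, −20 °C → rt
Reagents that add atoms: pivaloyl chloride, CC(C)(C)C(=O)Cl (its atoms are present in 14 only)
Why: N-acylation of the oxazolidinone through a mixed anhydride under LiCl/Et3N is mild enough to avoid deconjugation or E/Z scrambling of the 3-methylenoyl unit and aza-Michael addition to the hindered enone.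

Step 10
Reactants: 15 3-[(E)-6-{2,2-dimethyl-5-[(E)-3-oxopent-1-en-1-yl]-1,3-dioxan-5-yl}-3-methylhex-2-enoyl]oxazolidin-2-one
Product: 16 3-[(E)-6-{2,2-dimethyl-5-[(1E,3Z)-3-(triisopropylsilyloxy)penta-1,3-dien-1-yl]-1,3-dioxan-5-yl}-3-methylhex-2-enoyl]oxazolidin-2-one
Conditions: TIPSOTf (1.1 equiv), Et3N, CH2Cl2, −78 → 0 °C
Reagents that add atoms: triisopropylsilyl triflate, CC(C)[Si](OS(=O)(=O)C(F)(F)F)(C(C)C)C(C)C
Why: Soft enolisation (silyl triflate/amine): the ketone can enolise only toward C8 because C4 is quaternary, the protocol gives the (Z)-enol ether whose methyl points outward in the s-cis diene, and one equivalent of silylating agent leaves the far less basic imide alone.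

Step 11
Reactants: 16 3-[(E)-6-{2,2-dimethyl-5-[(1E,3Z)-3-(triisopropylsilyloxy)penta-1,3-dien-1-yl]-1,3-dioxan-5-yl}-3-methylhex-2-enoyl]oxazolidin-2-one
Product: 17 3-[18,19-(isopropylidenedioxy)-7-(triisopropylsilyloxy)-12,13,14,15,16-pentanorlabd-6-en-11-oyl]oxazolidin-2-one (trans-fused; 5α-H, 8β-CH3, 9β-acyl, 10β-CH3)
Conditions: [Cu((R,R)-tBu-box)](SbF6)2 (10 mol %, from CuCl2, AgSbF6 and 2,2'-(propane-2,2-diyl)bis[(4R)-4-tert-butyl-4,5-dihydro-1,3-oxazole]), 4 Å molecular sieves, CH2Cl2, 25 °C
Reagents that add atoms: none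
Why: Proposed new method: chelation of both imide carbonyl oxygens by the square-planar divalent-copper cation makes the s-cis (E)-enoyl unit a much better acceptor, and the diene C5=C6–C7=C8 adds to C9=C10 in a concerted, asynchronous, suprafacial [4+2] cycloaddition whose regiochemistry is fixed by the tether and not by the frontier coefficients (the C7 oxygen polarises the diene toward C8, which here meets the α-carbon C9, so it helps only by raising the HOMO, whereas the C8 methyl and the C4 branch on C5 polarise in the useful sense and the geminal substitution at C4 favours the folded conformer). The closest known reaction type is the [Cu(tBu-box)](SbF6)2-catalysed intramolecular Diels–Alder reaction of (E,E,E)-undeca-2,8,10-trienoyl oxazolidinones to trans-fused octalins, and the new elements are the β,β-disubstituted dienophile, the quaternary carbon next to the diene and the 2-silyloxy diene. Ring B closes as the six-membered cycloadduct ring through C5–C10 and C8–C9, and ring A closes in the fused mode as the six-membered ring made of C10, the four tether atoms C1–C4 and C5, with the tether in a chair-like fold. C9 and C10 follow from the (E)-alkene (C11 and the C10 methyl stay cis), C5 from the (E)-C5=C6 bond combined with the endo position of the chelated carbonyl (C4 ends cis to C11 and to the C10 methyl, so H5 is anti to the angular methyl and the fusion is trans), and C8 from the (Z)-enol ether, whose outward methyl ends cis to C11. The absolute sense rests on the ligand alone: in the square-planar chelate a tert-butyl group of the (R,R)-ligand covers the Re face of C9, so the diene reaches the Si face, which is the face required for 17. The step needs endo over exo and one enantioface, the first secured by the chelated (E)-imide and the second by the ligand, and it has no intramolecular Mukaiyama–Michael rival because attack of C8 on C10 would have to form a nine-membered ring.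

Step 12
Reactants: 17 trans-fused imide adduct
Product: 18 18,19-(isopropylidenedioxy)-7-(triisopropylsilyloxy)-12,13,14,15,16-pentanorlabd-6-en-11-ol
Conditions: LiBH4, MeOH (1 equiv), Et2O, 0 °C
Reagents that add atoms: none
Why: Reductive cleavage of an N-acyl oxazolidinone with LiBH4 delivers the C11 primary alcohol without touching C9, the silyl enol ether or the ketal.

Step 13
Reactants: 18 C11 alcohol
Product: 19 18,19-(isopropylidenedioxy)-7-(triisopropylsilyloxy)-12,13,14,15,16-pentanorlabd-6-en-11-al
Conditions: Dess–Martin periodinane, pyridine, CH2Cl2, 0 °C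
Reagents that add atoms: none
Why: Pyridine-buffered Dess–Martin oxidation gives the aldehyde under non-acidic conditions that spare the triisopropylsilyl enol ether and the ketal.

Step 14
Reactants: 19 C11 aldehyde
Product: 20 18,19-(isopropylidenedioxy)-7-(triisopropylsilyloxy)-13,14,15,16-tetranorlabda-6,11-diene (9β-vinyl)
Conditions: Ph3PCH3Br, KOtBu, THF, 0 °C; then 19, 0 °C → rt
Reagents that add atoms: methyltriphenylphosphonium bromide, C[P+](c1ccccc1)(c1ccccc1)c1ccccc1.[Br-]
Why: Wittig methylenation adds C12 while C8 is still sp3, so no β,γ-unsaturated aldehyde is ever handled, and the equatorial formyl group is already the more stable C9 epimer, so the basic ylide cannot erode that centre.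

Step 15
Reactants: 20 9β-vinyl silyl enol ether
Product: 21 18,19-(isopropylidenedioxy)-13,14,15,16-tetranorlabd-11-en-7-one (8β-CH3 as formed in step 11)
Conditions: Bu4NF, AcOH, THF, 0 °C
Reagents that add atoms: none
Why: Fluoride desilylation of the silyl enol ether with acetic acid as proton source releases the C7 ketone by protonation at C6, and any epimerisation at C8 is harmless because that centre is removed in step 16.

Step 16
Reactants: 21 C7 ketone
Product: 23 18,19-(isopropylidenedioxy)-13,14,15,16-tetranorlabda-7,11-dien-7-yl trifluoromethanesulfonate, via bromomagnesium enolate 22 (not isolated)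
Conditions: iPr2NMgBr (from MeMgBr and iPr2NH), Et2O, reflux; then PhNTf2, THF, rt
Reagents that add atoms: methylmagnesium bromide, C[Mg]Br (MgBr present in 22 only); N-phenylbis(trifluoromethanesulfonimide), O=S(=O)(N(c1ccccc1)S(=O)(=O)C(F)(F)F)C(F)(F)F
Why: Thermodynamic enolate trapping: the magnesium amide lets the enolates equilibrate to the more substituted C7=C8 enolate, which the triflimide captures as the tetrasubstituted enol triflate, so the alkene is placed at C7=C8 rather than C6=C7 and the C8 stereocentre is deliberately erased.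

Step 17
Reactants: 23 C7 enol triflate
Product: 24 18,19-(isopropylidenedioxy)-13,14,15,16-tetranorlabda-7,11-diene
Conditions: Pd(OAc)2 (5 mol %), PPh3, HCO2H, Et3N, DMF, 60 °C
Reagents that add atoms: none
Why: Palladium-catalysed formate reduction of an enol triflate (oxidative addition to zerovalent palladium, formate exchange, decarboxylation, reductive elimination) replaces OTf by H without moving the ring double bond.

Step 18
Reactants: 24 7,11-diene ketal
Product: 25 13,14,15,16-tetranorlabda-7,11-diene-18,19-diol
Conditions: AcOH/H2O (4:1), 40 °C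
Reagents that add atoms: none
Why: Mild acidic ketal hydrolysis frees both C4 arms under conditions too weak to protonate the trisubstituted or the terminal alkene.

Step 19
Reactants: 25 18,19-diol
Product: 26 19-hydroxy-13,14,15,16-tetranorlabda-7,11-dien-18-yl 4-methylbenzenesulfonate (4α-CH2OTs equatorial, 4β-CH2OH axial)
Conditions: TsCl (1.05 equiv), pyridine, CH2Cl2, 0 °C
Reagents that add atoms: 4-toluenesulfonyl chloride, Cc1ccc(cc1)S(=O)(=O)Cl
Why: Site-selective sulfonylation: the equatorial C18 hydroxyl is open whereas the axial C19 hydroxyl is screened by the 1,3-diaxial C10 methyl, and this substrate-controlled choice makes C4 stereogenic with the required configuration.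

Step 20
Reactants: 26 C18 monotosylate
Product: 27 13,14,15,16-tetranorlabda-7,11-dien-19-ol (4α-CH3, 4β-CH2OH)
Conditions: LiEt3BH, THF, reflux
Reagents that add atoms: none
Why: SN2 hydride displacement of a hindered primary sulfonate with LiEt3BH, the reagent of choice for neopentyl tosylates, converts C18 into the methyl group while the two isolated alkenes are inert and the configuration at C4 is kept.

Step 21
Reactants: 27 C19 alcohol; 28 tigloyl chloride [(E)-2-methylbut-2-enoyl chloride]
Product: 29 13,14,15,16-tetranorlabda-7,11-dien-19-yl (E)-2-methylbut-2-enoate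
Conditions: DMAP (cat.), pyridine, CH2Cl2, 40 °C
Reagents that add atoms: none
Why: DMAP-catalysed acylation overcomes the hindrance of the axial neopentyl alcohol, and the tiglate is the thermodynamically preferred geometry, so it cannot drift.

Step 22
Reactants: 30 but-2-ynoic acid; 31 2-(trimethylsilyl)ethanol
Product: 32 2-(trimethylsilyl)ethyl but-2-ynoate
Conditions: DCC, DMAP (cat.), CH2Cl2, 0 °C → rt
Reagents that add atoms: none
Why: Steglich esterification installs the fluoride-labile ester before the iodide is present, so no nucleophilic catalyst ever meets a β-iodoenoate.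

Step 23
Reactants: 32 2-(trimethylsilyl)ethyl but-2-ynoate
Product: 33 2-(trimethylsilyl)ethyl (Z)-3-iodobut-2-enoate
Conditions: NaI, AcOH, 110 °C
Reagents that add atoms: sodium iodide, [Na+].[I-]
Why: Hydroiodination of a 2-ynoate (conjugate addition of iodide and anti protonation) gives the (Z)-3-iodoenoate with iodine cis to the ester, the geometry that becomes 13Z.

Step 24
Reactants: 29 C19 tiglate with 9β-vinyl group; 33 2-(trimethylsilyl)ethyl (Z)-3-iodobut-2-enoate
Product: 35 2-(trimethylsilyl)ethyl (13Z)-19-[(E)-2-methylbut-2-enoyloxy]labda-7,13-dien-15-oate, via B-alkyl-9-BBN adduct 34 (not isolated)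
Conditions: 9-BBN-H, THF, 0 °C → rt; then 33, PdCl2(dppf) (5 mol %), AsPh3, Cs2CO3, DMF/H2O, rt
Reagents that add atoms: 9-borabicyclo[3.3.1]nonane, [H]B1C2CCCC1CCC2 (boron unit present in 34 only)
Why: Hydroboration followed by B-alkyl Suzuki–Miyaura coupling: 9-BBN-H adds only to the monosubstituted alkene (boron at C12), leaving the ring alkene and the tiglate alone, and the coupling forms C12–C13 with retention of the iodoalkene geometry.

Step 25
Reactants: 35 2-(trimethylsilyl)ethyl ester
Product: 36 (13Z)-19-[(E)-2-methylbut-2-enoyloxy]labda-7,13-dien-15-oic acid (CNP0249147.2)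
Conditions: Bu4NF, THF, 0 °C → rt; then 0.1 M HCl
Reagents that add atoms: none
Why: Fluoride-induced β-elimination of the 2-(trimethylsilyl)ethyl ester frees the C15 acid without hydrolytic conditions, so the tiglate, both alkene geometries and all stereocentres are untouched.

Compound list
1 | geranyl acetate | CC(C)=CCC/C(C)=C/COC(C)=O | starting material
2 | secondary ozonide (1,2,4-trioxolane) of the 6,7-alkene of 1, racemic at the ring CH | CC(=O)OC/C=C(\C)CCC1OOC(C)(C)O1 | intermediate
3 | (E)-6-hydroxy-3-methylhex-2-en-1-yl acetate | CC(=O)OC/C=C(\C)CCCO | intermediate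
4 | triethyl methanetricarboxylate | CCOC(=O)C(C(=O)OCC)C(=O)OCC | starting material
5 | triethyl (E)-7-acetoxy-5-methylhept-5-ene-1,1,1-tricarboxylate | CC(=O)OC/C=C(\C)CCCC(C(=O)OCC)(C(=O)OCC)C(=O)OCC | intermediate
6 | (E)-2,2-bis(hydroxymethyl)-6-methyloct-6-ene-1,8-diol | OC/C=C(\C)CCCC(CO)(CO)CO | intermediate
7 | (E)-6-[5-(hydroxymethyl)-2,2-dimethyl-1,3-dioxan-5-yl]-3-methylhex-2-en-1-ol | OC/C=C(\C)CCCC1(CO)COC(C)(C)OC1 | intermediate
8 | (E)-6-[5-(hydroxymethyl)-2,2-dimethyl-1,3-dioxan-5-yl]-3-methylhex-2-enal | O=C/C=C(\C)CCCC1(CO)COC(C)(C)OC1 | intermediate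
9 | (E)-6-[5-(hydroxymethyl)-2,2-dimethyl-1,3-dioxan-5-yl]-3-methylhex-2-enoic acid | OC(=O)/C=C(\C)CCCC1(CO)COC(C)(C)OC1 | intermediate
10 | (E)-6-(5-formyl-2,2-dimethyl-1,3-dioxan-5-yl)-3-methylhex-2-enoic acid | OC(=O)/C=C(\C)CCCC1(C=O)COC(C)(C)OC1 | intermediate
11 | diethyl (2-oxobutyl)phosphonate | CCOP(=O)(CC(=O)CC)OCC | starting material
12 | (E)-6-{2,2-dimethyl-5-[(E)-3-oxopent-1-en-1-yl]-1,3-dioxan-5-yl}-3-methylhex-2-enoic acid | OC(=O)/C=C(\C)CCCC1(COC(C)(C)OC1)/C=C/C(=O)CC | intermediate
13 | 2-oxazolidinone | O=C1NCCO1 | starting material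
14 | mixed pivalic anhydride of 12 | CC(C)(C)C(=O)OC(=O)/C=C(\C)CCCC1(COC(C)(C)OC1)/C=C/C(=O)CC | intermediate
15 | enone imide, 3-[(E)-6-{2,2-dimethyl-5-[(E)-3-oxopent-1-en-1-yl]-1,3-dioxan-5-yl}-3-methylhex-2-enoyl]oxazolidin-2-one | O=C1OCCN1C(=O)/C=C(\C)CCCC2(COC(C)(C)OC2)/C=C/C(=O)CC | intermediate
16 | achiral trienoyl imide with (1E,3Z)-3-(triisopropylsilyloxy)penta-1,3-dienyl group (cycloaddition precursor) | O=C1OCCN1C(=O)/C=C(\C)CCCC2(COC(C)(C)OC2)/C=C/C(O[Si](C(C)C)(C(C)C)C(C)C)=C/C | intermediate
17 | trans-fused bicyclic imide, C7 silyl enol ether (5α-H, 8β-CH3, 9β-acyl, 10β-CH3) | CC1(C)OCC2(CO1)CCC[C@]3(C)[C@@H](C(=O)N4CCOC4=O)[C@@H](C)C(O[Si](C(C)C)(C(C)C)C(C)C)=C[C@@H]23 | intermediate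
18 | 18,19-(isopropylidenedioxy)-7-(triisopropylsilyloxy)-12,13,14,15,16-pentanorlabd-6-en-11-ol | CC1(C)OCC2(CO1)CCC[C@]3(C)[C@@H](CO)[C@@H](C)C(O[Si](C(C)C)(C(C)C)C(C)C)=C[C@@H]23 | intermediate
19 | 18,19-(isopropylidenedioxy)-7-(triisopropylsilyloxy)-12,13,14,15,16-pentanorlabd-6-en-11-al | CC1(C)OCC2(CO1)CCC[C@]3(C)[C@@H](C=O)[C@@H](C)C(O[Si](C(C)C)(C(C)C)C(C)C)=C[C@@H]23 | intermediate
20 | 18,19-(isopropylidenedioxy)-7-(triisopropylsilyloxy)-13,14,15,16-tetranorlabda-6,11-diene | CC1(C)OCC2(CO1)CCC[C@]3(C)[C@@H](C=C)[C@@H](C)C(O[Si](C(C)C)(C(C)C)C(C)C)=C[C@@H]23 | intermediate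
21 | 18,19-(isopropylidenedioxy)-13,14,15,16-tetranorlabd-11-en-7-one (8β-CH3) | CC1(C)OCC2(CO1)CCC[C@]3(C)[C@@H](C=C)[C@@H](C)C(=O)C[C@@H]23 | intermediate
22 | bromomagnesium C7=C8 enolate of 21 | CC1(C)OCC2(CO1)CCC[C@]3(C)[C@@H](C=C)C(C)=C(O[Mg]Br)C[C@@H]23 | intermediate
23 | 18,19-(isopropylidenedioxy)-13,14,15,16-tetranorlabda-7,11-dien-7-yl trifluoromethanesulfonate | CC1(C)OCC2(CO1)CCC[C@]3(C)[C@@H](C=C)C(C)=C(OS(=O)(=O)C(F)(F)F)C[C@@H]23 | intermediate
24 | 18,19-(isopropylidenedioxy)-13,14,15,16-tetranorlabda-7,11-diene | CC1(C)OCC2(CO1)CCC[C@]3(C)[C@@H](C=C)C(C)=CC[C@@H]23 | intermediate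
25 | 13,14,15,16-tetranorlabda-7,11-diene-18,19-diol | OCC1(CO)CCC[C@]2(C)[C@@H](C=C)C(C)=CC[C@@H]12 | intermediate
26 | 19-hydroxy-13,14,15,16-tetranorlabda-7,11-dien-18-yl 4-methylbenzenesulfonate | OC[C@@]1(COS(=O)(=O)c3ccc(C)cc3)CCC[C@]2(C)[C@@H](C=C)C(C)=CC[C@@H]12 | intermediate
27 | 13,14,15,16-tetranorlabda-7,11-dien-19-ol | OC[C@@]1(C)CCC[C@]2(C)[C@@H](C=C)C(C)=CC[C@@H]12 | intermediate
28 | tigloyl chloride | C/C=C(\C)C(=O)Cl | starting material
29 | 13,14,15,16-tetranorlabda-7,11-dien-19-yl (E)-2-methylbut-2-enoate | C/C=C(\C)C(=O)OC[C@@]1(C)CCC[C@]2(C)[C@@H](C=C)C(C)=CC[C@@H]12 | intermediate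
30 | but-2-ynoic acid | CC#CC(=O)O | starting material
31 | 2-(trimethylsilyl)ethanol | C[Si](C)(C)CCO | starting material
32 | 2-(trimethylsilyl)ethyl but-2-ynoate | CC#CC(=O)OCC[Si](C)(C)C | intermediate
33 | 2-(trimethylsilyl)ethyl (Z)-3-iodobut-2-enoate | I/C(C)=C\C(=O)OCC[Si](C)(C)C | intermediate
34 | 12-(9-borabicyclo[3.3.1]nonan-9-yl) adduct of 29 | C/C=C(\C)C(=O)OC[C@@]1(C)CCC[C@]2(C)[C@@H](CCB3C4CCCC3CCC4)C(C)=CC[C@@H]12 | intermediate
35 | 2-(trimethylsilyl)ethyl (13Z)-19-[(E)-2-methylbut-2-enoyloxy]labda-7,13-dien-15-oate | C/C=C(\C)C(=O)OC[C@@]1(C)CCC[C@]2(C)[C@@H](CC/C(C)=C\C(=O)OCC[Si](C)(C)C)C(C)=CC[C@@H]12 | intermediate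
36 | (13Z)-19-[(E)-2-methylbut-2-enoyloxy]labda-7,13-dien-15-oic acid (CNP0249147.2) | C/C=C(\C)C(=O)OC[C@@]1(C)CCC[C@]2(C)[C@@H](CC/C(C)=C\C(=O)O)C(C)=CC[C@@H]12 | target

Total step count: 25. Longest linear sequence: 23 (steps 1–21, 24 and 25). Steps 22 and 23 form the short branch to iodide 33.

Steps most likely to fail

First, step 11.
- The cycloaddition may be too slow. A β,β-disubstituted imide is only weakly activated by the copper cation, the forming C5–C10 bond joins a carbon next to quaternary C4 to the future quaternary C10, and the C7 oxygen polarises the diene in the unhelpful sense.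
- During a long reaction the Lewis acid may strip the silyl enol ether.
- Endo selectivity may erode, because the endo mode also places the C10 methyl under the diene and builds the 1,3-diaxial contact between C19 and C20.
- The fallback replaces catalyst control by auxiliary control with a much stronger, stoichiometric Lewis acid. This is the established dialkylaluminium chloride-promoted intramolecular Diels–Alder reaction of trienoyl 4-benzyl-oxazolidinones.
- It sets out from enone acid 12. Its mixed anhydride 14 is intercepted with (S)-4-benzyl-2-oxazolidinone (LiCl, Et3N) to give the chiral enone imide F1, and TIPSOTf/Et3N converts this into the chiral (Z)-silyl dienol ether F2.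
- Me2AlCl (1.4 equiv, CH2Cl2, −30 °C) then forms the cationic aluminium chelate, in which the benzyl group blocks the C9 Re face. Endo cyclisation on the Si face gives the auxiliary-bearing trans-fused adduct F3.
- Minor diastereomers are removed by chromatography or crystallisation, so enantiopurity no longer depends on a catalyst. LiBH4 cleavage as in step 12 returns to the route at alcohol 18.

Second, step 16.
- Enolate equilibration may be incomplete, or strain between the C8 methyl and the C9 vinyl group may reduce the preference for the tetrasubstituted enolate. Triflation would then occur toward C6 and the alkene would end up in the wrong position after step 17.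
- The fallback replaces enolate regiocontrol by a stereoelectronically controlled elimination and sets out from ketone 21.
- K2CO3 in MeOH equilibrates C8 to the equatorial methyl epimer, 8-epi-ketone F4.
- LiBH(sBu)3 (THF, −78 °C) attacks from the equatorial side to give the axial 7α-alcohol F5.
- POCl3 in pyridine effects anti elimination through the axial 8β-hydrogen toward the more substituted alkene. This returns to the route at diene 24.

Third, step 19.
- Discrimination between the two primary neopentyl hydroxyl groups in the sulfonylation may be poor. In addition, the hydroxy tosylate may close to a spiro-oxetane under the basic hydride of step 20.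
- The fallback moves the differentiation from O-sulfonylation to the displacement step, where the rate difference is far larger and no free hydroxyl remains. It sets out from diol 25.
- Excess TsCl with DMAP in pyridine at 40 °C gives the 18,19-bis-tosylate F6.
- LiEt3BH displaces only the equatorial C18 sulfonate, because backside approach to C19 runs into the C10 methyl. This gives the 19-tosylate F7.
- Na/naphthalene (THF, −78 °C) cleaves the S–O bond of F7 and returns to the route at alcohol 27.

Further compounds
F1 | step 11 | (S)-4-benzyl-3-[(E)-6-{2,2-dimethyl-5-[(E)-3-oxopent-1-en-1-yl]-1,3-dioxan-5-yl}-3-methylhex-2-enoyl]oxazolidin-2-one | CCC(=O)/C=C/C1(COC(C)(C)OC1)CCC/C(C)=C/C(=O)N2[C@@H](Cc3ccccc3)COC2=O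
F2 | step 11 | (1E,3Z)-3-(triisopropylsilyloxy)penta-1,3-dienyl derivative of F1 | C/C=C(O[Si](C(C)C)(C(C)C)C(C)C)/C=C/C1(COC(C)(C)OC1)CCC/C(C)=C/C(=O)N2[C@@H](Cc3ccccc3)COC2=O
F3 | step 11 | trans-fused adduct carrying the (S)-4-benzyl-oxazolidinone (ring configuration as in 17) | CC1(C)OCC2(CO1)CCC[C@]3(C)[C@@H](C(=O)N4[C@@H](Cc5ccccc5)COC4=O)[C@@H](C)C(O[Si](C(C)C)(C(C)C)C(C)C)=C[C@@H]23
F4 | step 16 | 18,19-(isopropylidenedioxy)-13,14,15,16-tetranorlabd-11-en-7-one, 8α-CH3 epimer | CC1(C)OCC2(CO1)CCC[C@]3(C)[C@@H](C=C)[C@H](C)C(=O)C[C@@H]23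
F5 | step 16 | 18,19-(isopropylidenedioxy)-13,14,15,16-tetranorlabd-11-en-7α-ol (8α-CH3) | CC1(C)OCC2(CO1)CCC[C@]3(C)[C@@H](C=C)[C@H](C)[C@H](O)C[C@@H]23
F6 | step 19 | 13,14,15,16-tetranorlabda-7,11-diene-18,19-diyl bis(4-methylbenzenesulfonate) | Cc1ccc(cc1)S(=O)(=O)OCC2(COS(=O)(=O)c3ccc(C)cc3)CCC[C@]4(C)[C@@H](C=C)C(C)=CC[C@@H]24
F7 | step 19 | 13,14,15,16-tetranorlabda-7,11-dien-19-yl 4-methylbenzenesulfonate | Cc1ccc(cc1)S(=O)(=O)OC[C@@]2(C)CCC[C@]3(C)[C@@H](C=C)C(C)=CC[C@@H]23
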